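(The readings were computed for an exercise; noise was put on by code.)

At early times the dusk run already showed the two substrates parting: after 0.500 min the left-handed substrate read 45.2% and the right-handed substrate 48.6%.

all flasks: left-handed substrate 0.051 M; right-handed substrate 0.051 M; free catalyst 0.51 mM
- spring: reagent 0.020 M; added ligand 1.1 mM; run made earlier
- summer: reagent 0.082 M; added ligand 1.1 mM; run made earlier
- dusk: reagent 0.0408 M; added ligand 0.55 mM; run made earlier
- flask: reagent 0.0408 M; added ligand 1.1 mM; time 6.0 min

- spring (time / min: left-handed substrate / %, right-handed substrate / %): 0.500: 48.1, 50.4; 1.00: 44.6, 49.0; 1.50: 44.6, 49.9; 2.00: 43.2, 49.0; 2.50: 42.7, 49.1; 3.00: 41.5, 48.0; 4.00: 39.1, 49.2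
- summer (time / min: left-handed substrate / %, right-handed substrate / %): 0.500: 43.0, 49.8; 1.00: 38.4, 48.1; 1.50: 34.5, 47.7; 2.00: 30.6, 48.0; 2.50: 28.8, 45.6; 3.00: 26.5, 46.1; 4.00: 23.8, 46.5
- dusk (time / min: left-handed substrate / %, right-handed substrate / %): 0.250: 47.0, 50.0; 0.500: 45.2, 48.6; 1.00: 42.1, 48.8; 2.00: 36.5, 47.2; 4.00: 29.0, 47.7

(readings scatter by 0.5 percentage points)

- free catalyst is single-handed; left-handed substrate and right-handed substrate are mirror images of each other, charged as a racemate, each of them at the stated concentration
- steps thought possible: free catalyst + left-handed substrate <-> catalyst intermediate A; free catalyst + right-handed substrate <-> catalyst intermediate B; reagent + catalyst intermediate A -> free catalyst + left-handed product; reagent + catalyst intermediate B -> free catalyst + right-handed product; 2 reagent -> homo dimer; free catalyst + added ligand <-> idle complex; left-handed product <-> right-handed product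
- an excess is below zero if the other one leads

* part of the left-handed substrate and right-handed substrate charged together that has reacted at 6.0 min
* excess of left-handed product over right-handed product in the product at 6.0 min
* excess of right-handed substrate over left-handed substrate among what is left of the two at 6.0 min

How far would the new flask go? At 4.00 min the spring and summer runs, with the new flask's ligand charge and with reagent charges on either side of its own, had lost 11.7% and 29.7% of the substrate charged, a mean of 20.7%. Dusk, with the new flask's reagent and half its ligand, had lost 23.3%. That was 1.13 times the mean, less than the 1.50 times as long that the new flask was to run, so I took dusk's last reading as my estimate for the new flask: about 23.3% reacted, with a substrate excess of 24.4%.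

How was that loss shared? I defined the ledger excess, the left-handed substrate's loss minus the right-handed substrate's loss, over their sum, and dusk's last reading gave 80.3%.

Does the product keep it? The ledger excess describes the product as made, under kinetic control. The listed step between the two products could erase it, since mirror images at thermodynamic control show no excess, and the readings of these runs are of the two substrates. So I left the product excess to that step's half-life against 6.0 min.

The forecast gave 22.3% reacted, a product excess of 79% and a substrate excess of 22.5%, “assuming no product racemisation; the data cannot test this”.

The new flask gave 23.0% reacted, a product excess of 1.26% and a substrate excess of 22.4%.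

    free catalyst + left-handed substrate ⇌ catalyst intermediate A (K = 25.5 L mol⁻¹, k = 251 L mol⁻¹ s⁻¹)
    free catalyst + right-handed substrate ⇌ catalyst intermediate B (K = 8.40 L mol⁻¹, k = 211 L mol⁻¹ s⁻¹)
    reagent + catalyst intermediate A → free catalyst + left-handed product (k = 26.3 L mol⁻¹ s⁻¹)
    reagent + catalyst intermediate B → free catalyst + right-handed product (k = 8.66 L mol⁻¹ s⁻¹)
    2 reagent → homo dimer (k = 0.0420 L mol⁻¹ s⁻¹)
    free catalyst + added ligand ⇌ idle complex, settled at all times (K = 1600 L mol⁻¹)
    left-handed product ⇌ right-handed product (k = 0.0282 s⁻¹)

The two products relaxed toward each other with a half-life of 0.205 min by that step alone, short against the 6.0 min of the run. The ledger excess of the new flask, from its substrates, came to 74.9%, far above its product excess of 1.26%. In the neighbour flask with 0.010 M of reagent, 7.41% reacted and the substrate excess was 6.25%, so the ledger excess was 78.2%, while its product excess stood at 1.57%.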